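Remark on the chemistry: germacrane numbering is used for every intermediate (ring C1–C10; C11, C12, C13 on C7; C14 on C10; C15 on C4). The descriptor at C6 is S in the open-chain and butenolide intermediates and R in the bicyclic lactones, with no change in spatial arrangement.

## Analysis of the target

The target is a germacranolide: a ten-membered carbocycle (C1–C10) fused through C6 and C7 to an α-methylene-γ-butyrolactone (C12 carbonyl, lactone oxygen on C6, C11=C13 methylene). The carbocycle holds two trisubstituted alkenes, C1=C10 with the C14 aldehyde and C4=C5 with the C15 hydroxymethyl group. In both alkenes the ring carbons are cis to each other; each is E by the sequence rules only because CHO and CH2OH outrank the ring carbons. The three contiguous stereocentres C6, C7 and C8 are all R: H6 and H7 are trans (trans-fused lactone) and C8 carries the 3-methylbutanoate. The sensitive groups are the exocyclic enoate (a Michael acceptor), the enal, the primary allylic alcohol, and the C8 oxygen, which sits γ to the lactone carbonyl and can translactonise when it is a free alkoxide. The synthesis is hard because a medium ring with two ring-cis alkenes must be closed, three stereocentres sit on a flexible ring, and the allylic carbons C14 and C15 are at different oxidation levels. The route rests on one feature: C7 is the β-carbon of the lactone carbonyl C12 and is bonded to the oxygen-bearing C8, which is the pattern left by a C8 ketyl radical adding to the β-carbon of a butenolide whose γ-carbon is C6.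

## Retrosynthetic reasoning

**29 ⇒ 28.** The C14 aldehyde and the C15 alcohol are the most fragile groups and are released last, together, from the dimethyl acetal and the silyl ether of 28 by dilute aqueous acid. Nothing else in 28 responds to these conditions.

**28 ⇒ 26 ⇒ 24 ⇒ 23.** The C8 ester is cut at the acyl–oxygen bond, with anhydride 27 as acyl donor. The C11=C13 bond is cut by a Mannich–elimination sequence through amine 24 and its quaternary salt 25. Methylenation comes before acylation so that no ester α-hydrogens are present during enolate formation; the price is that 23 reacts as an alkoxide–enolate dianion.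

**23 ⇒ 22 (key disconnection).** The C7–C8 bond is cut. In the forward direction a ketyl radical generated at the C8 aldehyde of 22 by a divalent samarium reductant must add to C7 of the butenolide on the face opposite C5. This one step closes the carbocycle, completes the bicycle and creates C7 and C8; the only stereocentre needed beforehand is C6. Cutting elsewhere in the ring would require C7 and C8 to be built in an open chain first.

**22 ⇒ 21 ⇒ 20.** The β,γ-unsaturated aldehyde is prone to conjugation, so it is made in the last step before the ring closure from alcohol 21, which comes from triethylsilyl ether 20. The C8 silyl group must be removable beside the C15 silyl ether, the acetal and the base-sensitive butenolide.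

**20 ⇒ 19 ⇒ 18 ⇒ 16 + 17.** The acetal of 20 comes from enal 19 under aprotic conditions. The butenolide is cut at C7=C11 by ring-closing metathesis of acrylate 18, made from carbinol 16 and acid chloride 17. The butenolide is introduced late because its C6 hydrogen is both γ to the carbonyl and allylic, and would not survive the basic and hydridic steps that build the chain.

**16 ⇒ 15 ⇒ 12 + 13.** The C6–C7 bond is formed by catalytic asymmetric addition of the zinc reagent 14 (made from 13) to enal 12. This is the only stereocentre set by a reagent. The amide of 15 is reduced to the aldehyde of 16 only after the addition, so that one aldehyde is present at a time.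

**12 ⇒ 11 ⇒ 10 ⇒ 9.** Lactone 9 is opened to hydroxy amide 10, which separates C14 from C8. Direct reduction of 9 would give a lactol tying the two carbons together, and a C14 acetal made beside a free C8 hydroxyl under acid would close to a five-membered cyclic acetal. In 10 the two primary alcohols differ: only C6 is allylic, so an allylic-selective oxidation gives 11 and the remaining C8 alcohol is silylated to 12 without a protecting group at C6.

**9 ⇒ 7 + 8.** The C1=C10 alkene is cut by Horner–Wadsworth–Emmons olefination of aldehyde 7 with phosphonate 8. The lactone of 8 supplies C14, C10, C9 and C8 in one piece, and the preferred E-alkylidene lactone is the required ring-cis geometry.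

**7 ⇒ 6 ⇒ 4 + 5.** The C3–C4 bond is cut by a Negishi coupling of vinyl iodide 4 with zinc homoenolate 5, with retention of alkene geometry. An acetal-masked C1 aldehyde would need aqueous acid for its release, which the allylic silyl ether of 6 would not survive; the ester is released reductively instead.

**4 ⇒ 2 ⇒ 1.** The C4–I bond and the C4=C5 geometry come from hydroxyl-directed hydroalumination–iodination of 2. The free hydroxyl of monosilyl ether 2 directs the regiochemistry, so C15 is the silylated end and C6 the free end.

## Alternatives that were turned down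

**Alternative 1:** The disconnection is the C4=C5 alkene with C15 at the ester level. In the forward step, within one open chain, a phosphonoacetate anion at C4 would add to an α-silyloxy aldehyde at C5 and lose phosphate, closing the carbocycle as A1.
- For it: the olefination is ionic and predictable, and the thermodynamically preferred E-enoate is the ring-cis geometry. All three stereocentres are fixed before the ring closes, so the key step carries no stereochemical risk; on that point it is stronger than the chosen route.
- Against it: a ten-membered ring is a poor case for this olefination (oligomers compete). The C5 aldehyde has an epimerisable, eliminable α-oxygen centre at C6 under the basic conditions. The C6/C7/C8 stereotriad with its branched C11 unit must be assembled in an open chain. A1 is still far from the target: it needs C15 ester reduction, two benzyl ether removals, oxidation of C12, lactonisation and acylation.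
- Comparison: the chosen route makes C7, C8 and the lactone-fused bicycle in the ring closure itself and needs only four steps afterwards.

**Alternative 2:** No ring bond of the target is cut; a transannular C1–C6 bond is added in the retrosynthetic direction. In the forward step, in a cis-fused bicyclo[4.4.0]decane framework, a C6 alkoxide pushes, the C1–C6 bond breaks and a spiro-epoxide C–O bond at C10 opens, releasing the ten-membered dienone A2 with its C1=C10 alkene and free C14 alcohol.
- For it: fragmentation is the most dependable way to reach a ten-membered ring, since no medium-ring transition state has to be reached, and the C1=C10 geometry follows stereospecifically from the bicyclic precursor. On ring formation it is stronger than the chosen route.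
- Against it: a heavily substituted bicycle with the right relative configuration at the carbinol, the epoxide and the ring fusion must be built and then destroyed. In A2 the C6 ketone still has to be reduced from the correct face of a flexible ring, C7 is epimerisable next to it, C12 must be oxidised and lactonised, C14 oxidised beside C15, and C13 added.
- Comparison: the chosen route is acyclic up to the ring closure, sets C6 directly as a carbinol by a catalytic addition, and has the lactone in place before the ring forms.

**Alternative 3:** The disconnection is C5–C6, next to the lactone oxygen. In the forward step a C5 alkenyl iodide is converted by a divalent chromium salt with a nickel co-catalyst into an alkenylchromium species that adds to a C6 aldehyde; the chromium alkoxide then closes onto a C12 ester, giving A3.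
- For it: this macrocyclisation has better precedent for ten-membered rings than a ketyl–olefin closure and tolerates all the functionality. A3 is the C8 triethylsilyl ether of 23, so the endgames are equally short. On reliability of the ring closure it is stronger.
- Against it: C7 and C8 must be set in an open chain, the C6 aldehyde is α-branched and epimerisable at C7, a stereodefined trisubstituted alkenyl iodide is needed, and the facial selectivity at C6 in the closure is unsecured (either epimer can lactonise).
- Comparison: the chosen route derives C7 and C8 from the single, easily made C6 centre during ring closure and reaches its precursor by a shorter sequence without an acyclic stereodiad.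

Key step: step 16

## Route

Step 1
Reactants: 1 but-2-yne-1,4-diol
Product: 2 4-[(tert-butyldimethylsilyl)oxy]but-2-yn-1-ol
Conditions: 1 (3 equiv), t-BuMe2SiCl (1 equiv), imidazole, DMF, 0 °C to rt
Reagents that add atoms: tert-butyldimethylsilyl chloride, CC(C)(C)[Si](C)(C)Cl
Why: Statistical monosilylation of a symmetrical diol; the excess of water-soluble 1 suppresses the bis-ether and is washed out.

Step 2
Reactants: 2 4-[(tert-butyldimethylsilyl)oxy]but-2-yn-1-ol
Product: 4 (Z)-4-[(tert-butyldimethylsilyl)oxy]-3-iodobut-2-en-1-ol, via cyclic alkenylaluminate 3 (not isolated)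
Conditions: NaAlH2(OCH2CH2OMe)2 (Red-Al), THF, 0 °C to rt; then I2, −78 to 0 °C
Reagents that add atoms: iodine, [I][I]
Why: Hydroxyl-directed trans-hydroalumination of a propargylic alcohol: the alkoxyaluminium hydride delivers hydride to the alkyne carbon next to the carbinol (C5) and leaves aluminium on C4 inside a five-membered ring, so iodinolysis with retention places iodine cis to CH2OH. Only the free hydroxyl can direct, which fixes the regiochemistry.

Step 3
Reactants: 4 (Z)-4-[(tert-butyldimethylsilyl)oxy]-3-iodobut-2-en-1-ol; 5 (3-ethoxy-3-oxopropyl)zinc bromide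
Product: 6 ethyl (E)-4-{[(tert-butyldimethylsilyl)oxy]methyl}-6-hydroxyhex-4-enoate (C3 chain cis to CH2OH)
Conditions: 5 (2.5 equiv), Pd(OAc)2 (cat.), SPhos, THF, 25–40 °C
Reagents that add atoms: none
Why: Negishi sp3–sp2 coupling with retention of alkene geometry; alkylzinc halides tolerate the free hydroxyl and the ester. The ester homoenolate serves as the C1–C3 unit because its later unmasking needs no acid.

Step 4
Reactants: 6 ethyl (E)-4-{[(tert-butyldimethylsilyl)oxy]methyl}-6-hydroxyhex-4-enoate
Product: 7 (E)-4-{[(tert-butyldimethylsilyl)oxy]methyl}-6-hydroxyhex-4-enal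
Conditions: i-Bu2AlH (2.2 equiv), CH2Cl2, −78 °C; aq. KNaC4H4O6
Reagents that add atoms: none
Why: Partial reduction of an ester with a hindered aluminium hydride at −78 °C, where the tetrahedral aluminium hemiacetal persists until work-up; one equivalent is spent on the hydroxyl.

Step 5
Reactants: 7 (E)-4-{[(tert-butyldimethylsilyl)oxy]methyl}-6-hydroxyhex-4-enal; 8 diethyl (2-oxooxolan-3-yl)phosphonate
Product: 9 (E)-3-[(E)-4-{[(tert-butyldimethylsilyl)oxy]methyl}-6-hydroxyhex-4-en-1-ylidene]oxolan-2-one
Conditions: 8, NaH, THF, 0 °C; then 7, 0 °C to rt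
Reagents that add atoms: none
Why: Horner–Wadsworth–Emmons olefination; the cyclic phosphonate should give mainly the E-alkylidene lactone (C2 trans to the lactone carbonyl, cis to the ring CH2), which is the ring-cis C1=C10 geometry, and any Z isomer is removed by chromatography. The stabilised anion does not deprotonate the hydroxyl.

Step 6
Reactants: 9 (E)-alkylidene lactone
Product: 10 (2E,6E)-6-{[(tert-butyldimethylsilyl)oxy]methyl}-8-hydroxy-2-(2-hydroxyethyl)-N-methoxy-N-methylocta-2,6-dienamide
Conditions: MeNH(OMe)·HCl, AlMe3, CH2Cl2, 0 °C to rt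
Reagents that add atoms: N,O-dimethylhydroxylamine hydrochloride, CNOC.Cl
Why: Weinreb aminolysis of a lactone by the aluminium amide opens the ring at the acyl carbon and separates C14 (amide) from C8 (free alcohol) without touching the alkene geometry.

Step 7
Reactants: 10 dihydroxy Weinreb amide
Product: 11 (2E,6E)-6-{[(tert-butyldimethylsilyl)oxy]methyl}-2-(2-hydroxyethyl)-N-methoxy-N-methyl-8-oxoocta-2,6-dienamide
Conditions: MnO2 (activated, excess), CH2Cl2, rt
Reagents that add atoms: none
Why: MnO2 oxidises only the allylic C6 alcohol and leaves the homoallylic C8 alcohol, so the two primary alcohols are told apart without a protecting group.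

Step 8
Reactants: 11 hydroxy enal Weinreb amide
Product: 12 (2E,6E)-6-{[(tert-butyldimethylsilyl)oxy]methyl}-N-methoxy-N-methyl-8-oxo-2-{2-[(triethylsilyl)oxy]ethyl}octa-2,6-dienamide
Conditions: Et3SiCl, imidazole, CH2Cl2, 0 °C
Reagents that add atoms: chlorotriethylsilane, CC[Si](Cl)(CC)CC
Why: Standard silylation of the remaining primary alcohol; the triethylsilyl group is chosen because it can later be removed beside the C15 tert-butyldimethylsilyl ether.

Step 9
Reactants: 12 enal Weinreb amide; 13 vinylmagnesium bromide
Product: 15 (2E,6E,8S)-6-{[(tert-butyldimethylsilyl)oxy]methyl}-8-hydroxy-N-methoxy-N-methyl-2-{2-[(triethylsilyl)oxy]ethyl}deca-2,6,9-trienamide, via divinylzinc 14 (not isolated)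
Conditions: 13, ZnCl2, THF, then 1,4-dioxane (magnesium salts filtered off); (−)-MIB (10 mol%), 12, toluene, −20 °C
Reagents that add atoms: none
Why: Amino-alcohol-catalysed enantioselective addition of an alkenylzinc reagent to an aldehyde. By analogy with dialkylzinc additions, (−)-MIB is expected to direct the vinyl group to the Si face of the enal, which gives the S carbinol at C6 (the spatial arrangement of C6 in the target); the Weinreb amide and silyl ethers are inert to the zinc reagent.

Step 10
Reactants: 15 (S)-dienyl carbinol Weinreb amide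
Product: 16 (2E,6E,8S)-6-{[(tert-butyldimethylsilyl)oxy]methyl}-8-hydroxy-2-{2-[(triethylsilyl)oxy]ethyl}deca-2,6,9-trienal
Conditions: i-Bu2AlH (2.5 equiv), THF, −78 °C; aq. KNaC4H4O6
Reagents that add atoms: none
Why: Reduction of a Weinreb amide to the aldehyde through the stable chelated aluminium adduct; the carbinol is carried as its aluminium alkoxide and the stereocentre is untouched.

Step 11
Reactants: 16 (S)-carbinol enal; 17 acryloyl chloride
Product: 18 (3S,4E,8E)-5-{[(tert-butyldimethylsilyl)oxy]methyl}-9-formyl-11-[(triethylsilyl)oxy]undeca-1,4,8-trien-3-yl prop-2-enoate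
Conditions: 17, i-Pr2NEt, CH2Cl2, −78 to 0 °C
Reagents that add atoms: none
Why: O-acylation of the secondary alcohol with an acid chloride under a hindered amine base at low temperature; the C–O bond of the stereocentre is not broken.

Step 12
Reactants: 18 (S)-acrylate
Product: 19 (2E,6E)-6-{[(tert-butyldimethylsilyl)oxy]methyl}-7-[(2S)-5-oxo-2,5-dihydrofuran-2-yl]-2-{2-[(triethylsilyl)oxy]ethyl}hepta-2,6-dienal
Conditions: second-generation Grubbs catalyst (5 mol%), CH2Cl2 (5 mM), 40 °C
Reagents that add atoms: none
Why: Ring-closing metathesis of an allyl acrylate to a butenolide: the catalyst loads on the terminal vinyl group and closes on the acrylate, while the trisubstituted alkenes and the enal are too hindered to take part.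

Step 13
Reactants: 19 butenolide enal
Product: 20 (5S)-5-[(1E,5E)-2-{[(tert-butyldimethylsilyl)oxy]methyl}-6-(dimethoxymethyl)-8-[(triethylsilyl)oxy]octa-1,5-dien-1-yl]furan-2(5H)-one
Conditions: MeOSiMe3 (3 equiv), Me3SiOTf (5 mol%), CH2Cl2, −78 °C; pyridine quench
Reagents that add atoms: methoxytrimethylsilane, CO[Si](C)(C)C
Why: Noyori acetalisation under aprotic conditions converts the enal into its dimethyl acetal without alkene migration; at −78 °C with a catalytic silyl triflate both silyl ethers and the allylic lactone C–O bond should stay intact. The acetal masks C14 against the reductant of the key step.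

Step 14
Reactants: 20 butenolide acetal triethylsilyl ether
Product: 21 (5S)-5-[(1E,5E)-2-{[(tert-butyldimethylsilyl)oxy]methyl}-6-(dimethoxymethyl)-8-hydroxyocta-1,5-dien-1-yl]furan-2(5H)-one
Conditions: HF·pyridine, excess pyridine, THF, 0 °C
Reagents that add atoms: none
Why: Buffered HF·pyridine cleaves a primary triethylsilyl ether much faster than a primary tert-butyldimethylsilyl ether; the medium is not basic enough to enolise the butenolide at C6 and not acidic enough to ionise the acetal.

Step 15
Reactants: 21 butenolide acetal alcohol
Product: 22 (3E,7E)-7-{[(tert-butyldimethylsilyl)oxy]methyl}-3-(dimethoxymethyl)-8-[(2S)-5-oxo-2,5-dihydrofuran-2-yl]octa-3,7-dienal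
Conditions: Dess–Martin periodinane, pyridine, CH2Cl2, 0 °C to rt; used at once
Reagents that add atoms: none
Why: Dess–Martin oxidation under pyridine buffer gives the β,γ-unsaturated aldehyde without moving the C1=C10 alkene into conjugation.

Step 16
Reactants: 22 seco-butenolide aldehyde
Product: 23 (3aR,4R,6E,10E,11aR)-10-{[(tert-butyldimethylsilyl)oxy]methyl}-6-(dimethoxymethyl)-4-hydroxy-3a,4,5,8,9,11a-hexahydrocyclodeca[b]furan-2(3H)-one (germacrane 6R,7R,8R)
Conditions: SmI2 (3 equiv), t-BuOH (4 equiv), THF, 22 added slowly to 2 mM final concentration, 0 °C to rt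
Reagents that add atoms: none
Why: Single-electron transfer from SmI2 to the C8 aldehyde gives a samarium-bound ketyl radical that adds to C7, the β-carbon of the butenolide; the resulting C11 radical next to the lactone carbonyl takes a second electron and the trivalent samarium enolate is protonated by t-BuOH. The closest known reaction type is the SmI2 ketyl–olefin cyclisation onto α,β-unsaturated esters and lactones, established for five- to eight-membered rings and extended here in ring size only. One ring is closed, the ten-membered carbocycle, in the 10-exo-trig mode (C11 stays outside the new ring), and this also completes the lactone-fused bicycle. C7 is controlled by the C6 centre: bonding on the butenolide face opposite the C5 substituent keeps the forming C7–C8 bond staggered to C6–C5 and leads to the less strained trans-fused bicycle. C8 is controlled by samarium bridging the ketyl oxygen and the lactone carbonyl oxygen, which holds O8 over the lactone and turns the C9 arm away from C11; combined with anti attack at C7 this arrangement corresponds to 8R. The step needs the aldehyde to be reduced before the butenolide, which the absence of HMPA and the mild proton source should secure, and it needs cyclisation to outrun dimerisation and simple reduction, for which high dilution, the persistent samarium ketyl and the two ring-cis alkenes that pre-fold the chain are relied on.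

Step 17
Reactants: 23 hydroxy lactone
Product: 24 (3aR,4R,6E,10E,11aR)-10-{[(tert-butyldimethylsilyl)oxy]methyl}-6-(dimethoxymethyl)-3-[(dimethylamino)methyl]-4-hydroxy-3a,4,5,8,9,11a-hexahydrocyclodeca[b]furan-2(3H)-one (both C3 epimers)
Conditions: LiN(i-Pr)2 (2.3 equiv), THF, −78 °C; Me2N=CH2 iodide (Eschenmoser salt), −78 to 0 °C
Reagents that add atoms: N,N-dimethylmethyleneiminium iodide, C[N+](C)=C.[I-]
Why: Mannich reaction of a lactone enolate: the first equivalent of base forms the C8 alkoxide, the second the C11 enolate, which is aminomethylated. The new C11 centre is removed in the next step, so its configuration does not matter.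

Step 18
Reactants: 24 Mannich base
Product: 26 (3aR,4R,6E,10E,11aR)-10-{[(tert-butyldimethylsilyl)oxy]methyl}-6-(dimethoxymethyl)-4-hydroxy-3-methylidene-3a,4,5,8,9,11a-hexahydrocyclodeca[b]furan-2(3H)-one, via trimethylammonium iodide 25 (not isolated)
Conditions: MeI, CH2Cl2/MeOH, rt; then aq. NaHCO3, CH2Cl2, rt
Reagents that add atoms: none
Why: Quaternisation of the amine followed by E1cB elimination of the ammonium group under bicarbonate gives the α-methylene lactone; the base is too mild to move the alkene into the ring or to disturb C7.

Step 19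
Reactants: 26 α-methylene lactone alcohol; 27 3-methylbutanoic anhydride
Product: 28 (3aR,4R,6E,10E,11aR)-10-{[(tert-butyldimethylsilyl)oxy]methyl}-6-(dimethoxymethyl)-3-methylidene-2-oxo-2,3,3a,4,5,8,9,11a-octahydrocyclodeca[b]furan-4-yl 3-methylbutanoate
Conditions: 27, DMAP (cat.), pyridine, CH2Cl2, 0 °C to rt
Reagents that add atoms: none
Why: DMAP-catalysed acylation of the secondary C8 alcohol with an anhydride, with retention at C8.

Step 20
Reactants: 28 protected target
Product: 29 (3aR,4R,6E,10E,11aR)-6-formyl-10-(hydroxymethyl)-3-methylidene-2-oxo-2,3,3a,4,5,8,9,11a-octahydrocyclodeca[b]furan-4-yl 3-methylbutanoate (target)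
Conditions: 1 M aq. HCl, THF, 0 °C to rt
Reagents that add atoms: water, O
Why: Dilute aqueous acid hydrolyses the enal dimethyl acetal and cleaves the primary silyl ether in one operation; the lactone, the ester and the methylene group are stable to these conditions.

## Compound list

1 | but-2-yne-1,4-diol | OCC#CCO | starting material
2 | 4-[(tert-butyldimethylsilyl)oxy]but-2-yn-1-ol | OCC#CCO[Si](C)(C)C(C)(C)C | intermediate
3 | sodium alkenylaluminate: five-membered 1,2-oxaluminole ring (Al–O–CH2–CH=C), two 2-methoxyethoxy groups on Al, CH2OSi(t-Bu)Me2 on the Al-bound carbon | [Na+].COCCO[Al-]1(OCCOC)OCC=C1CO[Si](C)(C)C(C)(C)C | intermediate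
4 | (Z)-4-[(tert-butyldimethylsilyl)oxy]-3-iodobut-2-en-1-ol (iodine cis to CH2OH) | OC/C=C(\I)CO[Si](C)(C)C(C)(C)C | intermediate
5 | (3-ethoxy-3-oxopropyl)zinc bromide | CCOC(=O)CC[Zn]Br | starting material
6 | ethyl (E)-4-{[(tert-butyldimethylsilyl)oxy]methyl}-6-hydroxyhex-4-enoate | CCOC(=O)CC/C(CO[Si](C)(C)C(C)(C)C)=C\CO | intermediate
7 | (E)-4-{[(tert-butyldimethylsilyl)oxy]methyl}-6-hydroxyhex-4-enal | O=CCC/C(CO[Si](C)(C)C(C)(C)C)=C\CO | intermediate
8 | diethyl (2-oxooxolan-3-yl)phosphonate | CCOP(=O)(OCC)C1CCOC1=O | starting material
9 | (E)-3-[(E)-4-{[(tert-butyldimethylsilyl)oxy]methyl}-6-hydroxyhex-4-en-1-ylidene]oxolan-2-one | O=C1OCC/C1=C\CC/C(CO[Si](C)(C)C(C)(C)C)=C\CO | intermediate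
10 | (2E,6E)-6-{[(tert-butyldimethylsilyl)oxy]methyl}-8-hydroxy-2-(2-hydroxyethyl)-N-methoxy-N-methylocta-2,6-dienamide | CON(C)C(=O)/C(CCO)=C/CC/C(CO[Si](C)(C)C(C)(C)C)=C\CO | intermediate
11 | (2E,6E)-6-{[(tert-butyldimethylsilyl)oxy]methyl}-2-(2-hydroxyethyl)-N-methoxy-N-methyl-8-oxoocta-2,6-dienamide | CON(C)C(=O)/C(CCO)=C/CC/C(CO[Si](C)(C)C(C)(C)C)=C\C=O | intermediate
12 | (2E,6E)-6-{[(tert-butyldimethylsilyl)oxy]methyl}-N-methoxy-N-methyl-8-oxo-2-{2-[(triethylsilyl)oxy]ethyl}octa-2,6-dienamide | CON(C)C(=O)/C(CCO[Si](CC)(CC)CC)=C/CC/C(CO[Si](C)(C)C(C)(C)C)=C\C=O | intermediate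
13 | vinylmagnesium bromide | C=C[Mg]Br | starting material
14 | divinylzinc | C=C[Zn]C=C | intermediate
15 | (2E,6E,8S)-6-{[(tert-butyldimethylsilyl)oxy]methyl}-8-hydroxy-N-methoxy-N-methyl-2-{2-[(triethylsilyl)oxy]ethyl}deca-2,6,9-trienamide | CON(C)C(=O)/C(CCO[Si](CC)(CC)CC)=C/CC/C(CO[Si](C)(C)C(C)(C)C)=C\[C@@H](O)C=C | intermediate
16 | (2E,6E,8S)-6-{[(tert-butyldimethylsilyl)oxy]methyl}-8-hydroxy-2-{2-[(triethylsilyl)oxy]ethyl}deca-2,6,9-trienal | O=C/C(CCO[Si](CC)(CC)CC)=C/CC/C(CO[Si](C)(C)C(C)(C)C)=C\[C@@H](O)C=C | intermediate
17 | acryloyl chloride | C=CC(=O)Cl | starting material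
18 | (3S,4E,8E)-5-{[(tert-butyldimethylsilyl)oxy]methyl}-9-formyl-11-[(triethylsilyl)oxy]undeca-1,4,8-trien-3-yl prop-2-enoate | O=C/C(CCO[Si](CC)(CC)CC)=C/CC/C(CO[Si](C)(C)C(C)(C)C)=C\[C@@H](OC(=O)C=C)C=C | intermediate
19 | (2E,6E)-6-{[(tert-butyldimethylsilyl)oxy]methyl}-7-[(2S)-5-oxo-2,5-dihydrofuran-2-yl]-2-{2-[(triethylsilyl)oxy]ethyl}hepta-2,6-dienal | O=C/C(CCO[Si](CC)(CC)CC)=C/CC/C(CO[Si](C)(C)C(C)(C)C)=C\[C@H]1OC(=O)C=C1 | intermediate
20 | (5S)-5-[(1E,5E)-2-{[(tert-butyldimethylsilyl)oxy]methyl}-6-(dimethoxymethyl)-8-[(triethylsilyl)oxy]octa-1,5-dien-1-yl]furan-2(5H)-one | COC(OC)/C(CCO[Si](CC)(CC)CC)=C/CC/C(CO[Si](C)(C)C(C)(C)C)=C\[C@H]1OC(=O)C=C1 | intermediate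
21 | (5S)-5-[(1E,5E)-2-{[(tert-butyldimethylsilyl)oxy]methyl}-6-(dimethoxymethyl)-8-hydroxyocta-1,5-dien-1-yl]furan-2(5H)-one | COC(OC)/C(CCO)=C/CC/C(CO[Si](C)(C)C(C)(C)C)=C\[C@H]1OC(=O)C=C1 | intermediate
22 | (3E,7E)-7-{[(tert-butyldimethylsilyl)oxy]methyl}-3-(dimethoxymethyl)-8-[(2S)-5-oxo-2,5-dihydrofuran-2-yl]octa-3,7-dienal | O=CC/C(C(OC)OC)=C\CC/C(CO[Si](C)(C)C(C)(C)C)=C\[C@H]1OC(=O)C=C1 | intermediate
23 | (3aR,4R,6E,10E,11aR)-10-{[(tert-butyldimethylsilyl)oxy]methyl}-6-(dimethoxymethyl)-4-hydroxy-3a,4,5,8,9,11a-hexahydrocyclodeca[b]furan-2(3H)-one | C1C(=O)O[C@@H]2/C=C(/CO[Si](C)(C)C(C)(C)C)CC/C=C(/C(OC)OC)C[C@@H](O)[C@@H]12 | intermediate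
24 | (3aR,4R,6E,10E,11aR)-10-{[(tert-butyldimethylsilyl)oxy]methyl}-6-(dimethoxymethyl)-3-[(dimethylamino)methyl]-4-hydroxy-3a,4,5,8,9,11a-hexahydrocyclodeca[b]furan-2(3H)-one (both C3 epimers) | CN(C)CC1C(=O)O[C@@H]2/C=C(/CO[Si](C)(C)C(C)(C)C)CC/C=C(/C(OC)OC)C[C@@H](O)[C@@H]12 | intermediate
25 | trimethylammonium iodide of 24 (NMe3+ in place of NMe2, iodide counter-ion) | C[N+](C)(C)CC1C(=O)O[C@@H]2/C=C(/CO[Si](C)(C)C(C)(C)C)CC/C=C(/C(OC)OC)C[C@@H](O)[C@@H]12.[I-] | intermediate
26 | (3aR,4R,6E,10E,11aR)-10-{[(tert-butyldimethylsilyl)oxy]methyl}-6-(dimethoxymethyl)-4-hydroxy-3-methylidene-3a,4,5,8,9,11a-hexahydrocyclodeca[b]furan-2(3H)-one | C=C1C(=O)O[C@@H]2/C=C(/CO[Si](C)(C)C(C)(C)C)CC/C=C(/C(OC)OC)C[C@@H](O)[C@@H]12 | intermediate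
27 | 3-methylbutanoic anhydride | CC(C)CC(=O)OC(=O)CC(C)C | starting material
28 | (3aR,4R,6E,10E,11aR)-10-{[(tert-butyldimethylsilyl)oxy]methyl}-6-(dimethoxymethyl)-3-methylidene-2-oxo-2,3,3a,4,5,8,9,11a-octahydrocyclodeca[b]furan-4-yl 3-methylbutanoate | C=C1C(=O)O[C@@H]2/C=C(/CO[Si](C)(C)C(C)(C)C)CC/C=C(/C(OC)OC)C[C@@H](OC(=O)CC(C)C)[C@@H]12 | intermediate
29 | (3aR,4R,6E,10E,11aR)-6-formyl-10-(hydroxymethyl)-3-methylidene-2-oxo-2,3,3a,4,5,8,9,11a-octahydrocyclodeca[b]furan-4-yl 3-methylbutanoate | C=C1C(=O)O[C@@H]2/C=C(/CO)CC/C=C(/C=O)C[C@@H](OC(=O)CC(C)C)[C@@H]12 | target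

## Step count and least certain steps

Total step count: 20. Longest linear sequence: 20 steps (from 1; compounds 5, 8, 13, 17 and 27 are purchased).

**Step 16 (key step).** The most likely failure is premature reduction. The ketyl may be reduced and protonated to alcohol 21, or the butenolide may take up electrons with opening of its allylic C–O bond, before the strained ten-membered transition state is reached; closure on the wrong face at C8 is a second, lesser risk. The fallback replaces the radical closure by an allylmetal addition that makes the same C7–C8 bond. It sets out from 16. Acylation with 2-(chloromethyl)acryloyl chloride (i-Pr2NEt, −78 °C) gives the 2-(chloromethyl)acrylate F1. Ring-closing metathesis with the second-generation Hoveyda–Grubbs catalyst in toluene at 80 °C gives the 3-(chloromethyl)butenolide enal F2. Acetalisation as in step 13 gives the dimethyl acetal F3, desilylation as in step 14 gives the alcohol F4, and Dess–Martin oxidation gives the aldehyde F5. Intramolecular Nozaki–Hiyama allylation (CrCl2, catalytic LiI, THF, high dilution) then converts the allylic chloride into an allylchromium species whose γ-carbon C7 adds to the C8 aldehyde; this closes the ring and forms the C11=C13 methylene in the same step. The closed chair transition state of such additions points to the anti adduct, that is the C8 epimer of 26, the 8-epi alcohol F6. Mitsunobu esterification of F6 with 3-methylbutanoic acid (PPh3, diisopropyl azodicarboxylate) inverts C8 and comes back to the route at 28. The same inversion is the remedy if the radical closure itself favours the wrong face at C8.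

**Step 9.** Poor facial selectivity is the main risk, because the E-configured β,β-disubstituted enal and the Lewis-basic Weinreb amide can disturb the zinc amino-alkoxide catalyst, and residual magnesium salts promote a racemic background addition. The fallback replaces vinyl addition by alkyne addition and semi-hydrogenation. It sets out from 12. Addition of trimethylsilylacetylene under Me2Zn with a ProPhenol ligand (antipode chosen for Si-face delivery) gives the silylated propargylic alcohol F7. C-desilylation with K2CO3 in MeOH gives the terminal alkyne F8. Semi-hydrogenation (H2, Pd/CaCO3 poisoned with Pb(OAc)2, quinoline) comes back to the route at 15.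

**Step 14.** The risk is loss of the acetal by intramolecular exchange: once the C8 hydroxyl is free, traces of acid let it close onto C14 to a five-membered cyclic methyl acetal, and the C15 silyl ether may be partly lost as well. The fallback sets out from 20 and uses oxidative desilylation with IBX in DMSO, which cleaves a primary triethylsilyl ether beside a tert-butyldimethylsilyl ether and oxidises the liberated alcohol in the same flask. It comes back to the route at 22; the hydroxy acetal never accumulates and no new compound is made (F0).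

**Step 17.** The risk is translactonisation and incomplete enolisation: the C8 lithium alkoxide can attack the lactone carbonyl and move the lactone from O6 to O8 before the second deprotonation, and the dianion is a sluggish nucleophile. The fallback works through a mono-anion with the alcohol masked. It sets out from 23. Me3SiCl and imidazole give the C8 trimethylsilyl ether F9. LiN(i-Pr)2 (1.1 equiv) and Eschenmoser salt give the Mannich base F10. MeI gives the ammonium iodide F11, and aqueous NaHCO3 gives the α-methylene lactone silyl ether F12. Buffered HF·pyridine removes the trimethylsilyl group and comes back to the route at 26.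

**Step 4.** Over-reduction to the primary alcohol is the risk, since the neighbouring C6 aluminium alkoxide may let the tetrahedral intermediate collapse before work-up. The fallback uses a nitrile as the aldehyde precursor, which cannot be over-reduced. It sets out from 4. Negishi coupling with (2-cyanoethyl)zinc bromide under the conditions of step 3 gives the hydroxy nitrile F13. Reduction with i-Bu2AlH stops at the N-aluminio imine, and hydrolysis with aqueous tartaric acid comes back to the route at 7.

## Further compounds

F1 | step 16 | 2-(chloromethyl)acrylate of carbinol 16: (3S,4E,8E)-5-{[(tert-butyldimethylsilyl)oxy]methyl}-9-formyl-11-[(triethylsilyl)oxy]undeca-1,4,8-trien-3-yl 2-(chloromethyl)prop-2-enoate | O=C/C(CCO[Si](CC)(CC)CC)=C/CC/C(CO[Si](C)(C)C(C)(C)C)=C\[C@@H](OC(=O)C(=C)CCl)C=C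
F2 | step 16 | 3-(chloromethyl)butenolide enal: (2E,6E)-6-{[(tert-butyldimethylsilyl)oxy]methyl}-7-[(2R)-4-(chloromethyl)-5-oxo-2,5-dihydrofuran-2-yl]-2-{2-[(triethylsilyl)oxy]ethyl}hepta-2,6-dienal | O=C/C(CCO[Si](CC)(CC)CC)=C/CC/C(CO[Si](C)(C)C(C)(C)C)=C\[C@H]1OC(=O)C(CCl)=C1
F3 | step 16 | (5R)-3-(chloromethyl)-5-[(1E,5E)-2-{[(tert-butyldimethylsilyl)oxy]methyl}-6-(dimethoxymethyl)-8-[(triethylsilyl)oxy]octa-1,5-dien-1-yl]furan-2(5H)-one | COC(OC)/C(CCO[Si](CC)(CC)CC)=C/CC/C(CO[Si](C)(C)C(C)(C)C)=C\[C@H]1OC(=O)C(CCl)=C1
F4 | step 16 | (5R)-3-(chloromethyl)-5-[(1E,5E)-2-{[(tert-butyldimethylsilyl)oxy]methyl}-6-(dimethoxymethyl)-8-hydroxyocta-1,5-dien-1-yl]furan-2(5H)-one | COC(OC)/C(CCO)=C/CC/C(CO[Si](C)(C)C(C)(C)C)=C\[C@H]1OC(=O)C(CCl)=C1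
F5 | step 16 | (3E,7E)-7-{[(tert-butyldimethylsilyl)oxy]methyl}-8-[(2R)-4-(chloromethyl)-5-oxo-2,5-dihydrofuran-2-yl]-3-(dimethoxymethyl)octa-3,7-dienal | O=CC/C(C(OC)OC)=C\CC/C(CO[Si](C)(C)C(C)(C)C)=C\[C@H]1OC(=O)C(CCl)=C1
F6 | step 16 | C8 epimer of 26: (3aR,4S,6E,10E,11aR)-10-{[(tert-butyldimethylsilyl)oxy]methyl}-6-(dimethoxymethyl)-4-hydroxy-3-methylidene-3a,4,5,8,9,11a-hexahydrocyclodeca[b]furan-2(3H)-one | C=C1C(=O)O[C@@H]2/C=C(/CO[Si](C)(C)C(C)(C)C)CC/C=C(/C(OC)OC)C[C@H](O)[C@@H]12
F7 | step 9 | (2E,6E,8R)-6-{[(tert-butyldimethylsilyl)oxy]methyl}-8-hydroxy-N-methoxy-N-methyl-2-{2-[(triethylsilyl)oxy]ethyl}-10-(trimethylsilyl)deca-2,6-dien-9-ynamide | CON(C)C(=O)/C(CCO[Si](CC)(CC)CC)=C/CC/C(CO[Si](C)(C)C(C)(C)C)=C\[C@@H](O)C#C[Si](C)(C)C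
F8 | step 9 | (2E,6E,8R)-6-{[(tert-butyldimethylsilyl)oxy]methyl}-8-hydroxy-N-methoxy-N-methyl-2-{2-[(triethylsilyl)oxy]ethyl}deca-2,6-dien-9-ynamide | CON(C)C(=O)/C(CCO[Si](CC)(CC)CC)=C/CC/C(CO[Si](C)(C)C(C)(C)C)=C\[C@@H](O)C#C
F0 | step 14 | none | none
F9 | step 17 | C8 O-trimethylsilyl ether of 23 | C1C(=O)O[C@@H]2/C=C(/CO[Si](C)(C)C(C)(C)C)CC/C=C(/C(OC)OC)C[C@@H](O[Si](C)(C)C)[C@@H]12
F10 | step 17 | C8 O-trimethylsilyl ether of Mannich base 24 (both C11 epimers) | CN(C)CC1C(=O)O[C@@H]2/C=C(/CO[Si](C)(C)C(C)(C)C)CC/C=C(/C(OC)OC)C[C@@H](O[Si](C)(C)C)[C@@H]12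
F11 | step 17 | C8 O-trimethylsilyl ether of ammonium iodide 25 | C[N+](C)(C)CC1C(=O)O[C@@H]2/C=C(/CO[Si](C)(C)C(C)(C)C)CC/C=C(/C(OC)OC)C[C@@H](O[Si](C)(C)C)[C@@H]12.[I-]
F12 | step 17 | C8 O-trimethylsilyl ether of 26 | C=C1C(=O)O[C@@H]2/C=C(/CO[Si](C)(C)C(C)(C)C)CC/C=C(/C(OC)OC)C[C@@H](O[Si](C)(C)C)[C@@H]12
F13 | step 4 | (E)-4-{[(tert-butyldimethylsilyl)oxy]methyl}-6-hydroxyhex-4-enenitrile | N#CCC/C(CO[Si](C)(C)C(C)(C)C)=C\CO
A1 | alternative 1 | ten-membered triene carbocycle with C15 methyl ester on the ring-cis C4=C5 alkene, C6 triethylsilyl ether, C8 4-methoxybenzyl ether, 3-[(4-methoxybenzyl)oxy]prop-1-en-2-yl on C7 and C14 dimethyl acetal | C=C(COCc1ccc(OC)cc1)[C@H]1[C@H](O[Si](CC)(CC)CC)/C=C(/C(=O)OC)CC/C=C(/C(OC)OC)C[C@H]1OCc1ccc(OC)cc1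
A2 | alternative 2 | ten-membered cis,cis-dienone with C6 ketone, C14 allylic alcohol, C15 tert-butyldimethylsilyl ether, C8 triethylsilyl ether and 2-[(4-methoxybenzyl)oxy]ethyl on C7 | O=C1/C=C(/CO[Si](C)(C)C(C)(C)C)CC/C=C(/CO)C[C@@H](O[Si](CC)(CC)CC)[C@H]1CCOCc2ccc(OC)cc2
A3 | alternative 3 | C8 triethylsilyl ether of hydroxy lactone 23 (trans-fused, no C13 methylene) | C1C(=O)O[C@@H]2/C=C(/CO[Si](C)(C)C(C)(C)C)CC/C=C(/C(OC)OC)C[C@@H](O[Si](CC)(CC)CC)[C@@H]12
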